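**Plan**
- Retrosynthesis: after the three O-protecting groups are removed, one operation is cut at C4–C4a, C2–O1 and C3–OH, leading back to an o-iodoaryl ester of a 2-arylacrylic acid; the ester C–O bond, the aryl–C3 bond (Negishi) and the aryl–prenyl bond (ortho-lithiation) follow.
- Forward: ring B is completed first (silyl ether, prenyl between the two OMe groups, bromide, acrylate, acid) and esterified with 2-iodo-3,5-bis(MOM-oxy)phenol (ring A); ring C, the only ring that is made, closes in the key step.
- Enabling feature: C4a lies between the oxygen-bearing carbons C8a and C5 of the phloroglucinol ring A, so an acyl group parked on O1 can be handed to a C4a carbanion (1,3 O→C shift). This unmasks O1 as a phenoxide within six-ring reach of the acrylate CH2 (C2), and because C3 is the α-carbon of the new C4 ketone, the closure leaves C3 as a planar enolate.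
- Stereochemistry: the single stereocentre C3 is never carried through the route; it is created from that enolate by oxygen transfer from a camphor-derived N-sulfonyloxaziridine (reagent control), all material passing through the same trigonal intermediate.

Key step: step 9

Assumption: the [(8,8-dimethoxycamphoryl)sulfonyl]oxaziridine of the (1R)-10-camphorsulfonic acid series is taken to deliver oxygen to the Si face of C3 of the chromanone enolate (Si-face attack gives 3S); this sense rests on analogy and must be confirmed on first use, and if it is opposite, the antipodal reagent from (1S)-10-camphorsulfonic acid is substituted with no other change.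

**Step 1**
Reactants: 1 2,4-dimethoxyphenol
Product: 2 (2,4-dimethoxyphenoxy)triisopropylsilane
Conditions: TIPSCl, imidazole, DMF, rt
Reagents that add atoms: chlorotriisopropylsilane, CC(C)[Si](Cl)(C(C)C)C(C)C
Why: Silylation of a phenol with a silyl chloride and imidazole; the bulky, weakly coordinating OTIPS group is chosen because it should not direct lithiation to its own ortho position and tolerates organolithium reagents.

**Step 2**
Reactants: 2 (2,4-dimethoxyphenoxy)triisopropylsilane; 3 1-bromo-3-methylbut-2-ene (prenyl bromide)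
Product: 5 [2,4-dimethoxy-3-(3-methylbut-2-en-1-yl)phenoxy]triisopropylsilane, via aryllithium 4 (not isolated)
Conditions: n-BuLi, THF, 0 °C → rt; CuBr·SMe2 (10 mol %), then 3, −40 °C → rt
Reagents that add atoms: none
Why: Directed ortho-metalation should take place at the carbon flanked by the two methoxy groups (cooperative 1,3-effect, as in 1,3-dimethoxy- and 1,2,4-trimethoxybenzene), and copper-catalysed SN2 allylation of the aryllithium installs the linear prenyl group.

**Step 3**
Reactants: 5 [2,4-dimethoxy-3-(3-methylbut-2-en-1-yl)phenoxy]triisopropylsilane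
Product: 6 [5-bromo-2,4-dimethoxy-3-(3-methylbut-2-en-1-yl)phenoxy]triisopropylsilane
Conditions: NBS (1.0 equiv), MeCN, −20 → 0 °C, dark
Reagents that add atoms: N-bromosuccinimide, O=C1CCC(=O)N1Br
Why: Electrophilic aromatic bromination at the only position that is para to one methoxy group and ortho to the other; the tris-oxygenated ring should react faster than the isolated trisubstituted alkene, which lacks a nucleophile or radical initiator to carry it further.

**Step 4**
Reactants: 6 [5-bromo-2,4-dimethoxy-3-(3-methylbut-2-en-1-yl)phenoxy]triisopropylsilane; 7 methyl 2-bromoprop-2-enoate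
Product: 10 methyl 2-[2,4-dimethoxy-3-(3-methylbut-2-en-1-yl)-5-(triisopropylsilyloxy)phenyl]prop-2-enoate, via aryllithium 8 (not isolated), via arylzinc chloride 9 (not isolated)
Conditions: n-BuLi, THF, −78 °C; ZnCl2, −78 → 0 °C; then 7, Pd(PPh3)4 (5 mol %), rt
Reagents that add atoms: none
Why: Bromine–lithium exchange, transmetalation to zinc and Negishi coupling with an α-bromoacrylate, a vinyl bromide activated for oxidative addition; the arylzinc tolerates the ester.

**Step 5**
Reactants: 10 methyl 2-[2,4-dimethoxy-3-(3-methylbut-2-en-1-yl)-5-(triisopropylsilyloxy)phenyl]prop-2-enoate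
Product: 11 2-[2,4-dimethoxy-3-(3-methylbut-2-en-1-yl)-5-(triisopropylsilyloxy)phenyl]prop-2-enoic acid
Conditions: LiOH·H2O, THF/H2O 3:1, 0 °C → rt; then 1 M HCl to pH 3, 0 °C
Reagents that add atoms: lithium hydroxide, [Li+].[OH-]
Why: Saponification of a methyl ester; the aryl TIPS ether of an electron-rich, ortho-substituted phenol should survive dilute lithium hydroxide at or below room temperature.

**Step 6**
Reactants: 12 benzene-1,3,5-triol (phloroglucinol)
Product: 13 3,5-bis(methoxymethoxy)phenol
Conditions: MOMCl (2.0 equiv), i-Pr2NEt, DMF, 0 °C → rt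
Reagents that add atoms: chloromethyl methyl ether, COCCl
Why: Statistical O-alkylation of two of the three equivalent hydroxyl groups (Williamson-type acetal ether formation); the bis-ether is to be separated from mono- and tris-ether by chromatography.

**Step 7**
Reactants: 13 3,5-bis(methoxymethoxy)phenol
Product: 14 2-iodo-3,5-bis(methoxymethoxy)phenol
Conditions: I2 (1.0 equiv), NaHCO3, THF/H2O 1:1, 0 °C
Reagents that add atoms: iodine, II
Why: Electrophilic iodination of the phenoxide should occur ortho to the free hydroxyl group, the alternative position between the two MOM ethers being flanked on both sides; one equivalent of iodine limits di-iodination.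

**Step 8**
Reactants: 11 2-[2,4-dimethoxy-3-(3-methylbut-2-en-1-yl)-5-(triisopropylsilyloxy)phenyl]prop-2-enoic acid; 14 2-iodo-3,5-bis(methoxymethoxy)phenol
Product: 15 2-iodo-3,5-bis(methoxymethoxy)phenyl 2-[2,4-dimethoxy-3-(3-methylbut-2-en-1-yl)-5-(triisopropylsilyloxy)phenyl]prop-2-enoate
Conditions: DIC, DMAP (10 mol %), CH2Cl2, 0 °C → rt
Reagents that add atoms: none
Why: Steglich esterification (carbodiimide activation with DMAP as acyl-transfer catalyst) of an acid that has no α-hydrogen, so no ketene pathway is open.

**Step 9**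
Reactants: 15 2-iodo-3,5-bis(methoxymethoxy)phenyl 2-[2,4-dimethoxy-3-(3-methylbut-2-en-1-yl)-5-(triisopropylsilyloxy)phenyl]prop-2-enoate
Product: 19 (3S)-3-hydroxy-5,7-bis(methoxymethoxy)-3-[2,4-dimethoxy-3-(3-methylbut-2-en-1-yl)-5-(triisopropylsilyloxy)phenyl]-2,3-dihydro-4H-chromen-4-one, via aryllithium 16 (not isolated), via lithium aryloxide enone 17 (not isolated), via lithium enolate 18 (not isolated)
Conditions: n-BuLi (1.05 equiv), THF (0.02 M), −95 °C; −95 → −20 °C; then oxaziridine (1.5 equiv), −78 °C; AcOH, −78 °C
Reagents that add atoms: [(8,8-dimethoxycamphoryl)sulfonyl]oxaziridine of the (1R)-10-camphorsulfonic acid series, C1[C@]23CC[C@H](C2(C)C)C(OC)(OC)[C@@]34ON4S1(=O)=O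
Why: Proposed new method: iodine–lithium exchange at C4a should outrun any addition of n-BuLi to the non-enolisable acrylate ester, and the aryllithium, held between the O-acyl and OMOM groups, attacks its own ester carbonyl (4-exo-trig, then collapse of the tetrahedral intermediate; closest known type: the anionic Fries rearrangement of o-haloaryl esters triggered by halogen–metal exchange), which forms C4–C4a and in the same act frees O1 as a phenoxide. The phenoxide then adds to the terminal CH2 of the enone by 6-endo-trig oxa-Michael closure (the ring-closing event of the classical isoflavanone synthesis from α-methylene deoxybenzoins), forming C2–O1 and ring C and leaving C3 as a planar, tetrasubstituted lithium enolate. Wherever the aryloxide/enolate equilibrium lies, only the enolate carbon is oxidised by the N-sulfonyloxaziridine (closest known type: the Davis oxidation of 2-substituted 1-tetralone and 3-substituted chroman-4-one enolates), so all material should be funnelled to the 3-hydroxy ketone. The C3 stereocentre is set by reagent control: the camphor-derived oxaziridine is to deliver oxygen to the Si face of the enolate, which is rigidified by chelation of the metal between O4 and the peri 5-OMOM oxygen, and the substrate carries no other stereochemical information. The selectivities needed are exchange before addition (secured by the iodide and −95 °C), acyl transfer in preference to 6-endo conjugate attack of the aryllithium on the acrylate (the aryl plane stands orthogonal to the ester, which places the carbanion σ-orbital at the carbonyl carbon and away from the β-carbon) and O-closure (only O1 can reach C2), while the prenyl alkene, the silyl ether and the acetals are inert to all three events.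

**Step 10**
Reactants: 19 (3S)-3-hydroxy-5,7-bis(methoxymethoxy)-3-[2,4-dimethoxy-3-(3-methylbut-2-en-1-yl)-5-(triisopropylsilyloxy)phenyl]-2,3-dihydro-4H-chromen-4-one
Product: 20 (3S)-3-hydroxy-3-[5-hydroxy-2,4-dimethoxy-3-(3-methylbut-2-en-1-yl)phenyl]-5,7-bis(methoxymethoxy)-2,3-dihydro-4H-chromen-4-one
Conditions: TBAF, AcOH, THF, 0 °C
Reagents that add atoms: none
Why: Fluoride cleavage of an aryl silyl ether, buffered with acetic acid so that the α-hydroxy ketone and the liberated phenol are not exposed to basic fluoride.

**Step 11**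
Reactants: 20 (3S)-3-hydroxy-3-[5-hydroxy-2,4-dimethoxy-3-(3-methylbut-2-en-1-yl)phenyl]-5,7-bis(methoxymethoxy)-2,3-dihydro-4H-chromen-4-one
Product: 21 sophonorol D, (3S)-3,5,7-trihydroxy-3-[5-hydroxy-2,4-dimethoxy-3-(3-methylbut-2-en-1-yl)phenyl]-2,3-dihydro-4H-chromen-4-one
Conditions: HCl (1.25 M in MeOH), 0 → 35 °C
Reagents that add atoms: none
Why: Acid-catalysed transacetalisation of the two aryl MOM ethers in methanol (the chelated 5-O-MOM group being the more labile); the quaternary C3 cannot epimerise, its ionisation is disfavoured by the adjacent carbonyl group, and the prenyl group has no free ortho-hydroxyl neighbour with which to cyclise.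

**Compound list**
1 | 2,4-dimethoxyphenol | COc1ccc(O)c(OC)c1 | starting material
2 | (2,4-dimethoxyphenoxy)triisopropylsilane | COc1ccc(O[Si](C(C)C)(C(C)C)C(C)C)c(OC)c1 | intermediate
3 | 1-bromo-3-methylbut-2-ene (prenyl bromide) | CC(C)=CCBr | starting material
4 | [2,6-dimethoxy-3-(triisopropylsilyloxy)phenyl]lithium (lithium on the carbon between the two methoxy groups) | COc1ccc(O[Si](C(C)C)(C(C)C)C(C)C)c(OC)c1[Li] | intermediate
5 | [2,4-dimethoxy-3-(3-methylbut-2-en-1-yl)phenoxy]triisopropylsilane | COc1ccc(O[Si](C(C)C)(C(C)C)C(C)C)c(OC)c1CC=C(C)C | intermediate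
6 | [5-bromo-2,4-dimethoxy-3-(3-methylbut-2-en-1-yl)phenoxy]triisopropylsilane | COc1c(Br)cc(O[Si](C(C)C)(C(C)C)C(C)C)c(OC)c1CC=C(C)C | intermediate
7 | methyl 2-bromoprop-2-enoate | C=C(Br)C(=O)OC | starting material
8 | [2,4-dimethoxy-3-(3-methylbut-2-en-1-yl)-5-(triisopropylsilyloxy)phenyl]lithium | COc1c([Li])cc(O[Si](C(C)C)(C(C)C)C(C)C)c(OC)c1CC=C(C)C | intermediate
9 | chloro[2,4-dimethoxy-3-(3-methylbut-2-en-1-yl)-5-(triisopropylsilyloxy)phenyl]zinc | COc1c([Zn]Cl)cc(O[Si](C(C)C)(C(C)C)C(C)C)c(OC)c1CC=C(C)C | intermediate
10 | methyl 2-[2,4-dimethoxy-3-(3-methylbut-2-en-1-yl)-5-(triisopropylsilyloxy)phenyl]prop-2-enoate | COC(=O)C(=C)c1cc(O[Si](C(C)C)(C(C)C)C(C)C)c(OC)c(CC=C(C)C)c1OC | intermediate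
11 | 2-[2,4-dimethoxy-3-(3-methylbut-2-en-1-yl)-5-(triisopropylsilyloxy)phenyl]prop-2-enoic acid | OC(=O)C(=C)c1cc(O[Si](C(C)C)(C(C)C)C(C)C)c(OC)c(CC=C(C)C)c1OC | intermediate
12 | benzene-1,3,5-triol (phloroglucinol) | Oc1cc(O)cc(O)c1 | starting material
13 | 3,5-bis(methoxymethoxy)phenol | COCOc1cc(O)cc(OCOC)c1 | intermediate
14 | 2-iodo-3,5-bis(methoxymethoxy)phenol | COCOc1cc(O)c(I)c(OCOC)c1 | intermediate
15 | 2-iodo-3,5-bis(methoxymethoxy)phenyl 2-[2,4-dimethoxy-3-(3-methylbut-2-en-1-yl)-5-(triisopropylsilyloxy)phenyl]prop-2-enoate | C=C(C(=O)Oc1cc(OCOC)cc(OCOC)c1I)c1cc(O[Si](C(C)C)(C(C)C)C(C)C)c(OC)c(CC=C(C)C)c1OC | intermediate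
16 | aryllithium of 15 (lithium in place of iodine, between the ester oxygen and an OMOM group) | C=C(C(=O)Oc1cc(OCOC)cc(OCOC)c1[Li])c1cc(O[Si](C(C)C)(C(C)C)C(C)C)c(OC)c(CC=C(C)C)c1OC | intermediate
17 | lithium 2-{2-[2,4-dimethoxy-3-(3-methylbut-2-en-1-yl)-5-(triisopropylsilyloxy)phenyl]prop-2-enoyl}-3,5-bis(methoxymethoxy)phenoxide | C=C(C(=O)c1c(O[Li])cc(OCOC)cc1OCOC)c1cc(O[Si](C(C)C)(C(C)C)C(C)C)c(OC)c(CC=C(C)C)c1OC | intermediate
18 | lithium 3-[2,4-dimethoxy-3-(3-methylbut-2-en-1-yl)-5-(triisopropylsilyloxy)phenyl]-5,7-bis(methoxymethoxy)-2H-chromen-4-olate (C3=C4 enolate) | COCOc1cc(OCOC)c2c(c1)OCC(c1cc(O[Si](C(C)C)(C(C)C)C(C)C)c(OC)c(CC=C(C)C)c1OC)=C2O[Li] | intermediate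
19 | (3S)-3-hydroxy-5,7-bis(methoxymethoxy)-3-[2,4-dimethoxy-3-(3-methylbut-2-en-1-yl)-5-(triisopropylsilyloxy)phenyl]-2,3-dihydro-4H-chromen-4-one | COc1c(O[Si](C(C)C)(C(C)C)C(C)C)cc([C@]2(O)COc3cc(OCOC)cc(OCOC)c3C2=O)c(OC)c1CC=C(C)C | intermediate
20 | (3S)-3-hydroxy-3-[5-hydroxy-2,4-dimethoxy-3-(3-methylbut-2-en-1-yl)phenyl]-5,7-bis(methoxymethoxy)-2,3-dihydro-4H-chromen-4-one | COc1c(O)cc([C@]2(O)COc3cc(OCOC)cc(OCOC)c3C2=O)c(OC)c1CC=C(C)C | intermediate
21 | sophonorol D, (3S)-3,5,7-trihydroxy-3-[5-hydroxy-2,4-dimethoxy-3-(3-methylbut-2-en-1-yl)phenyl]-2,3-dihydro-4H-chromen-4-one | COc1c(O)cc([C@]2(O)COc3cc(O)cc(O)c3C2=O)c(OC)c1CC=C(C)C | target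

**Step count and risks**
Total step count: 11. Longest linear sequence: 9 steps (steps 1–5 and 8–11, from 2,4-dimethoxyphenol).

Steps most likely to fail:

Step 9 (the proposed method). The funnel may break down: aryloxide 17 may not close to enolate 18 in the aprotic medium, 18 may add to the enone of 17, or oxygen transfer to the lithium enolate in the presence of lithium iodide may show poor facial selectivity. The fallback separates the three events and runs each under its precedented conditions. It sets out from 15: iodine–lithium exchange and acyl migration at −95 °C are quenched cold with acetic acid to give 1-[2-hydroxy-4,6-bis(methoxymethoxy)phenyl]-2-[2,4-dimethoxy-3-(3-methylbut-2-en-1-yl)-5-(triisopropylsilyloxy)phenyl]prop-2-en-1-one F1. Potassium carbonate in ethanol closes this by protic oxa-Michael addition to racemic 5,7-bis(methoxymethoxy)-3-[2,4-dimethoxy-3-(3-methylbut-2-en-1-yl)-5-(triisopropylsilyloxy)phenyl]-2,3-dihydro-4H-chromen-4-one F2. The sodium enolate of F2 (NaHMDS, THF, −78 °C), in which the racemic C3–H centre is made planar, is hydroxylated with the same oxaziridine, and the route is rejoined at 19.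

Step 3. Chemoselectivity may be lost: bromonium formation at the prenyl alkene, with capture by the neighbouring methoxy oxygen or the ring, may compete with aromatic substitution. The fallback halogenates before the alkene is present. It sets out from 2: aryllithium 4 is quenched with iodine to give triisopropyl(3-iodo-2,4-dimethoxyphenoxy)silane F3, and NBS brominates this to (5-bromo-3-iodo-2,4-dimethoxyphenoxy)triisopropylsilane F4. Selective iodine–magnesium exchange (i-PrMgCl·LiCl, THF, −20 °C; the iodide between the two methoxy groups exchanges much faster than the bromide) and copper-catalysed allylation with 3 return to the route at 6.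

Step 4. The α-bromoacrylate may polymerise, or the arylzinc may add in conjugate fashion before cross-coupling. The fallback makes the alkene by olefination instead. It sets out from 6: bromine–lithium exchange and acylation with dimethyl oxalate (inverse addition, −78 °C) give methyl 2-[2,4-dimethoxy-3-(3-methylbut-2-en-1-yl)-5-(triisopropylsilyloxy)phenyl]-2-oxoacetate F5, and Wittig methylenation of the keto group (Ph3P=CH2, THF, −78 → 0 °C) returns to the route at 10.

**Further compounds**
F1 | step 9 | 1-[2-hydroxy-4,6-bis(methoxymethoxy)phenyl]-2-[2,4-dimethoxy-3-(3-methylbut-2-en-1-yl)-5-(triisopropylsilyloxy)phenyl]prop-2-en-1-one | C=C(C(=O)c1c(O)cc(OCOC)cc1OCOC)c1cc(O[Si](C(C)C)(C(C)C)C(C)C)c(OC)c(CC=C(C)C)c1OC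
F2 | step 9 | racemic 5,7-bis(methoxymethoxy)-3-[2,4-dimethoxy-3-(3-methylbut-2-en-1-yl)-5-(triisopropylsilyloxy)phenyl]-2,3-dihydro-4H-chromen-4-one | COc1c(O[Si](C(C)C)(C(C)C)C(C)C)cc(C2COc3cc(OCOC)cc(OCOC)c3C2=O)c(OC)c1CC=C(C)C
F3 | step 3 | triisopropyl(3-iodo-2,4-dimethoxyphenoxy)silane | COc1ccc(O[Si](C(C)C)(C(C)C)C(C)C)c(OC)c1I
F4 | step 3 | (5-bromo-3-iodo-2,4-dimethoxyphenoxy)triisopropylsilane | COc1c(Br)cc(O[Si](C(C)C)(C(C)C)C(C)C)c(OC)c1I
F5 | step 4 | methyl 2-[2,4-dimethoxy-3-(3-methylbut-2-en-1-yl)-5-(triisopropylsilyloxy)phenyl]-2-oxoacetate | COC(=O)C(=O)c1cc(O[Si](C(C)C)(C(C)C)C(C)C)c(OC)c(CC=C(C)C)c1OC
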